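**Assumption:** the sense of induction of the copper catalyst in step 7 cannot be predicted with certainty; the ligand antipode that delivers (R)-10 is used and the configuration is checked at chromene 11.

## Retrosynthetic overview

1. Target 24 ⇐ silyl/ester deprotection of 22.
2. 22 ⇐ Pd-catalysed Negishi C(sp3)–C(sp2) coupling of the alkylzinc from chromene iodide 13 with (E)-alkenyl iodide 21 (the two halves join at the C7–C8 bond of the side chain).
3. 21 ⇐ Z-selective Ando-type HWE of iodo-aldehyde 16 (from Zr-catalysed carboalumination of pent-4-yn-1-ol) with α-homoprenyl phosphonate 20.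
4. 13 ⇐ chromene 11 ⇐ Au(I) 6-endo hydroarylation of aryl propargyl ether 10 ⇐ Cu-catalysed enantioconvergent propargylic etherification of phenol 4 with racemic tertiary carbonate 9 (sets C2).
5. Rings: the benzene ring comes from hydroquinone; the pyran ring is the only ring formed (step 8), before fragment union.

## Route

**Step 1**
Reactants: 1 hydroquinone
Product: 2 4-[(triisopropylsilyl)oxy]phenol
Conditions: TIPSCl (1 equiv), imidazole, DMF, 0 °C → rt (1 used in 3-fold excess and recovered)
Reagents that add atoms: triisopropylsilyl chloride, CC(C)[Si](Cl)(C(C)C)C(C)C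
Why: statistical mono-O-silylation of a symmetrical diphenol, with excess diol suppressing the bis-silyl ether.

**Step 2**
Reactants: 2 4-[(triisopropylsilyl)oxy]phenol
Product: 3 2-hydroxy-5-[(triisopropylsilyl)oxy]benzaldehyde
Conditions: MgCl2, Et3N, (CH2O)n, MeCN, reflux
Reagents that add atoms: paraformaldehyde, C=O
Why: magnesium-phenoxide-directed ortho-formylation (Casnati–Skattebøl) is ortho-specific, and the para position is blocked.

**Step 3**
Reactants: 3 2-hydroxy-5-[(triisopropylsilyl)oxy]benzaldehyde
Product: 4 2-methyl-4-[(triisopropylsilyl)oxy]phenol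
Conditions: H2 (1 atm), 10% Pd/C, AcOH–EtOAc, rt
Reagents that add atoms: none
Why: hydrogenation to the o-hydroxybenzyl alcohol followed by acid-assisted benzylic hydrogenolysis gives the aryl methyl group without touching the aryl silyl ether.

**Step 4**
Reactants: 5 4-hydroxybutan-2-one
Product: 6 4-[(tert-butyldimethylsilyl)oxy]butan-2-one
Conditions: TBSCl, imidazole, CH2Cl2, 0 °C → rt
Reagents that add atoms: tert-butyldimethylsilyl chloride, CC(C)(C)[Si](C)(C)Cl
Why: standard silylation of a primary alcohol under mild base, which avoids β-elimination to methyl vinyl ketone.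

**Step 5**
Reactants: 6 4-[(tert-butyldimethylsilyl)oxy]butan-2-one; 7 ethynylmagnesium bromide
Product: 8 rac-5-[(tert-butyldimethylsilyl)oxy]-3-methylpent-1-yn-3-ol
Conditions: THF, −78 → 0 °C; aq. NH4Cl
Reagents that add atoms: none (7 is a numbered reactant)
Why: Grignard 1,2-addition of an acetylide to a methyl ketone gives the tertiary propargylic alcohol; the racemate is acceptable because step 7 is enantioconvergent.

**Step 6**
Reactants: 8 rac-5-[(tert-butyldimethylsilyl)oxy]-3-methylpent-1-yn-3-ol
Product: 9 rac-5-[(tert-butyldimethylsilyl)oxy]-3-methylpent-1-yn-3-yl methyl carbonate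
Conditions: LiHMDS (1.05 equiv), THF, −78 °C; ClCO2Me, −78 → 0 °C
Reagents that add atoms: methyl chloroformate, COC(=O)Cl
Why: O-acylation of the lithium alkoxide (O–H is far more acidic than the alkyne C–H) installs the leaving group for copper-allenylidene formation.

**Step 7**
Reactants: 4 2-methyl-4-[(triisopropylsilyl)oxy]phenol; 9 rac-carbonate
Product: 10 tert-butyldimethyl{[(3R)-3-methyl-3-{2-methyl-4-[(triisopropylsilyl)oxy]phenoxy}pent-4-yn-1-yl]oxy}silane
Conditions: Cu(MeCN)4PF6 (5 mol %), bulky C2-symmetric pybox (e.g. 4-isopropyl-5,5-diphenyl-pybox or a bulkier 4-aryl analogue from screening, 6 mol %) of the handedness required for (R)-10, iPr2NEt (1.5 equiv), THF, −20 °C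
Reagents that add atoms: none
Why: Proposed new method: Cu-acetylide formation and loss of CO2/MeO− convert both enantiomers of 9 into one planar Cu-allenylidene whose γ-carbon carries CH3 and the much larger CH2CH2OTBS arm, and the deep pybox pocket leaves one face open to outer-sphere attack by the phenoxide (enantioconvergent, sets C3 of 10 = C2 of the chromene as R); the closest known reactions are Cu–pybox asymmetric propargylic etherification of secondary propargylic esters with phenols, Cu-catalysed asymmetric amination of ketone-derived tertiary propargylic carbonates, and the racemic Cu-catalysed O-propargylation of phenols with tertiary carbonates, but enantioselective C–O formation at an acyclic methyl/primary-alkyl centre with an ortho-substituted phenol has, to my knowledge, not been shown.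

**Step 8**
Reactants: 10 (R)-aryl propargyl ether
Product: 11 (2R)-2-{2-[(tert-butyldimethylsilyl)oxy]ethyl}-2,8-dimethyl-6-[(triisopropylsilyl)oxy]-2H-chromene
Conditions: Ph3PAuNTf2 (3 mol %), CH2Cl2, rt
Reagents that add atoms: none
Why: Au(I) π-activation of the terminal alkyne triggers 6-endo-dig Friedel–Crafts hydroarylation at the only free ortho carbon and protodeauration; the C–O bond at the stereocentre is never broken, so configuration is retained (unlike the thermal Claisen route).

**Step 9**
Reactants: 11 (2R)-chromene bis-silyl ether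
Product: 12 2-{(2R)-2,8-dimethyl-6-[(triisopropylsilyl)oxy]-2H-chromen-2-yl}ethan-1-ol
Conditions: CSA (10 mol %), MeOH–CH2Cl2 (1:1), 0 °C
Reagents that add atoms: none
Why: mild acid methanolysis cleaves the primary alkyl TBS ether, while the aryl TIPS ether is acid-stable and the chromene tolerates catalytic acid at 0 °C.

**Step 10**
Reactants: 12 chromenyl ethanol
Product: 13 (2R)-2-(2-iodoethyl)-2,8-dimethyl-6-[(triisopropylsilyl)oxy]-2H-chromene
Conditions: PPh3, imidazole, I2 (premixed), CH2Cl2, 0 °C → rt
Reagents that add atoms: iodine, II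
Why: Appel-type iodination of a primary alcohol by SN2 on the alkoxyphosphonium; premixing PPh3/I2 keeps free iodine away from the chromene alkene.

**Step 11**
Reactants: 14 pent-4-yn-1-ol
Product: 15 (E)-5-iodo-4-methylpent-4-en-1-ol
Conditions: Me3Al (3 equiv), Cp2ZrCl2 (25 mol %), CH2Cl2, 0 °C → rt; then I2, THF, −30 → 0 °C
Reagents that add atoms: trimethylaluminium, C[Al](C)C; iodine, II
Why: Zr-catalysed Negishi carboalumination adds Me–Al syn and regioselectively (Al terminal), and iodinolysis with retention gives the E-alkenyl iodide.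

**Step 12**
Reactants: 15 (E)-5-iodo-4-methylpent-4-en-1-ol
Product: 16 (E)-5-iodo-4-methylpent-4-enal
Conditions: Dess–Martin periodinane, NaHCO3, CH2Cl2, 0 °C → rt
Reagents that add atoms: none
Why: mild, non-epimerising oxidation of a primary alcohol that leaves the alkenyl iodide intact.

**Step 13**
Reactants: 17 methyl bromoacetate
Product: 18 methyl 2-(diphenoxyphosphoryl)acetate
Conditions: (PhO)2P(O)H, Et3N, CH2Cl2, 0 °C → rt
Reagents that add atoms: diphenyl phosphite, O=[PH](Oc1ccccc1)Oc1ccccc1
Why: Michaelis–Becker-type P-alkylation of the diaryl phosphite by the activated bromide gives the Ando Z-selective HWE reagent.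

**Step 14**
Reactants: 18 methyl 2-(diphenoxyphosphoryl)acetate; 19 5-bromo-2-methylpent-2-ene
Product: 20 rac-methyl 2-(diphenoxyphosphoryl)-6-methylhept-5-enoate
Conditions: NaH, DMSO, rt → 45 °C
Reagents that add atoms: none
Why: C-alkylation of the stabilised phosphonoacetate anion with a primary bromide (SN2) installs the homoprenyl group that becomes the α-substituent of the enoate.

**Step 15**
Reactants: 20 phosphonate; 16 (E)-5-iodo-4-methylpent-4-enal
Product: 21 methyl (2Z,6E)-7-iodo-6-methyl-2-(4-methylpent-3-en-1-yl)hepta-2,6-dienoate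
Conditions: NaH, THF, 0 °C; then 16, −78 → 0 °C
Reagents that add atoms: none
Why: Ando-type Horner–Wadsworth–Emmons olefination with the diaryl phosphonate collapses kinetically through the syn-oxaphosphetane, giving the Z-enoate (ester cis to the β-chain; about 9:1 expected, minor isomer removed by chromatography).

**Step 16**
Reactants: 13 chromenyl ethyl iodide; 21 alkenyl iodide
Product: 22 methyl (2Z,6E)-9-{(2R)-2,8-dimethyl-6-[(triisopropylsilyl)oxy]-2H-chromen-2-yl}-6-methyl-2-(4-methylpent-3-en-1-yl)nona-2,6-dienoate
Conditions: (i) Zn dust (BrCH2CH2Br/TMSCl-activated), LiCl, THF, 40 °C; (ii) 21, Pd(OAc)2 (2 mol %), SPhos (4 mol %), THF, rt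
Reagents that add atoms: none
Why: Negishi coupling — zinc inserts only into the primary alkyl iodide, and the alkylzinc transmetalates to the alkenyl-Pd(II) formed from 21 with retention of the E geometry, forming the C7–C8 bond while tolerating ester, silyl ether and chromene.

**Step 17**
Reactants: 22 coupled silyl ether ester
Product: 23 methyl (2Z,6E)-9-[(2R)-6-hydroxy-2,8-dimethyl-2H-chromen-2-yl]-6-methyl-2-(4-methylpent-3-en-1-yl)nona-2,6-dienoate
Conditions: TBAF/AcOH (1:1), THF, 0 °C
Reagents that add atoms: none
Why: fluoride cleaves the aryl silyl ether rapidly, and buffering prevents base-mediated side reactions of the enoate.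

**Step 18**
Reactants: 23 phenol methyl ester
Product: 24 (R)-sargachromenol
Conditions: LiOH·H2O (10 equiv), THF–MeOH–H2O (3:1:1), degassed, Ar, 45 °C; then aq. citric acid to pH 4
Reagents that add atoms: lithium hydroxide (aqueous), [Li+].[OH-]
Why: BAc2 saponification of the hindered methyl ester under oxygen-free conditions, which does not touch the stereocentre or the alkenes.

## Compound list

1 | hydroquinone | Oc1ccc(O)cc1 | starting material
2 | 4-[(triisopropylsilyl)oxy]phenol | CC(C)[Si](Oc1ccc(O)cc1)(C(C)C)C(C)C | intermediate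
3 | 2-hydroxy-5-[(triisopropylsilyl)oxy]benzaldehyde | O=Cc1cc(O[Si](C(C)C)(C(C)C)C(C)C)ccc1O | intermediate
4 | 2-methyl-4-[(triisopropylsilyl)oxy]phenol | Cc1cc(O[Si](C(C)C)(C(C)C)C(C)C)ccc1O | intermediate
5 | 4-hydroxybutan-2-one | CC(=O)CCO | starting material
6 | 4-[(tert-butyldimethylsilyl)oxy]butan-2-one | CC(=O)CCO[Si](C)(C)C(C)(C)C | intermediate
7 | ethynylmagnesium bromide | C#C[Mg]Br | starting material
8 | rac-5-[(tert-butyldimethylsilyl)oxy]-3-methylpent-1-yn-3-ol | C#CC(C)(O)CCO[Si](C)(C)C(C)(C)C | intermediate
9 | rac-5-[(tert-butyldimethylsilyl)oxy]-3-methylpent-1-yn-3-yl methyl carbonate | C#CC(C)(CCO[Si](C)(C)C(C)(C)C)OC(=O)OC | intermediate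
10 | tert-butyldimethyl{[(3R)-3-methyl-3-{2-methyl-4-[(triisopropylsilyl)oxy]phenoxy}pent-4-yn-1-yl]oxy}silane | CC(C)(C)[Si](C)(C)OCC[C@](Oc1ccc(O[Si](C(C)C)(C(C)C)C(C)C)cc1C)(C)C#C | intermediate
11 | (2R)-2-{2-[(tert-butyldimethylsilyl)oxy]ethyl}-2,8-dimethyl-6-[(triisopropylsilyl)oxy]-2H-chromene | CC(C)(C)[Si](C)(C)OCC[C@]1(C)C=Cc2cc(O[Si](C(C)C)(C(C)C)C(C)C)cc(C)c2O1 | intermediate
12 | 2-{(2R)-2,8-dimethyl-6-[(triisopropylsilyl)oxy]-2H-chromen-2-yl}ethan-1-ol | OCC[C@]1(C)C=Cc2cc(O[Si](C(C)C)(C(C)C)C(C)C)cc(C)c2O1 | intermediate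
13 | (2R)-2-(2-iodoethyl)-2,8-dimethyl-6-[(triisopropylsilyl)oxy]-2H-chromene | ICC[C@]1(C)C=Cc2cc(O[Si](C(C)C)(C(C)C)C(C)C)cc(C)c2O1 | intermediate
14 | pent-4-yn-1-ol | C#CCCCO | starting material
15 | (E)-5-iodo-4-methylpent-4-en-1-ol | OCCC/C(C)=C/I | intermediate
16 | (E)-5-iodo-4-methylpent-4-enal | O=CCC/C(C)=C/I | intermediate
17 | methyl bromoacetate | COC(=O)CBr | starting material
18 | methyl 2-(diphenoxyphosphoryl)acetate | COC(=O)CP(=O)(Oc1ccccc1)Oc1ccccc1 | intermediate
19 | 5-bromo-2-methylpent-2-ene | CC(C)=CCCBr | starting material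
20 | rac-methyl 2-(diphenoxyphosphoryl)-6-methylhept-5-enoate | COC(=O)C(CCC=C(C)C)P(=O)(Oc1ccccc1)Oc1ccccc1 | intermediate
21 | methyl (2Z,6E)-7-iodo-6-methyl-2-(4-methylpent-3-en-1-yl)hepta-2,6-dienoate | CC(C)=CCC/C(=C/CC/C(C)=C/I)C(=O)OC | intermediate
22 | methyl (2Z,6E)-9-{(2R)-2,8-dimethyl-6-[(triisopropylsilyl)oxy]-2H-chromen-2-yl}-6-methyl-2-(4-methylpent-3-en-1-yl)nona-2,6-dienoate | CC(C)=CCC/C(=C/CC/C(C)=C/CC[C@]1(C)C=Cc2cc(O[Si](C(C)C)(C(C)C)C(C)C)cc(C)c2O1)C(=O)OC | intermediate
23 | methyl (2Z,6E)-9-[(2R)-6-hydroxy-2,8-dimethyl-2H-chromen-2-yl]-6-methyl-2-(4-methylpent-3-en-1-yl)nona-2,6-dienoate | CC(C)=CCC/C(=C/CC/C(C)=C/CC[C@]1(C)C=Cc2cc(O)cc(C)c2O1)C(=O)OC | intermediate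
24 | (R)-sargachromenol | CC(C)=CCC/C(=C/CC/C(C)=C/CC[C@]1(C)C=Cc2cc(O)cc(C)c2O1)C(=O)O | target

## Step count and risks

Total steps: 18.
Longest linear sequence: 10 steps (1 → 2 → 3 → step 7 → 8 → 9 → 10 → 16 → 17 → 18; the branch from 5 is also 10).

Three steps most likely to fail:

1. **Step 7 (proposed new Cu-catalysed enantioconvergent etherification).** Risks are insufficient Me versus CH2CH2OTBS discrimination, elimination to the enyne, and C-propargylation of the phenol. Fallback (known chemistry): Pd-catalysed asymmetric allylic etherification of phenol 4 with geometrically pure (Z)-5-(TBSO)-3-methylpent-2-enyl methyl carbonate, using a chiral diaminocyclohexane-derived bis(phosphinobenzamide) ligand, to give the branched tertiary allyl aryl ether. OsO4/NaIO4 cleavage of the vinyl group and Ohira–Bestmann homologation then rejoin the route at alkyne 10.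

2. **Step 8 (Au-catalysed 6-endo hydroarylation).** Risks are competing 5-exo closure, erosion of ee through C–O ionisation or a Claisen/allene pathway, and participation of the silyl ether oxygen. Fallback: close the pyran by ring-closing metathesis instead. Phenol 4 is formylated a second time and methylenated (Wittig) to the 6-vinyl phenol, which is etherified as in step 7; the alkyne is then semi-hydrogenated (Lindlar) and the diene cyclised with a Ru carbene, so the C–O stereocentre is again untouched.

3. **Step 15 (Z-selective HWE with the α-branched phosphonate).** Risks are inadequate Z:E ratio and difficult separation. Fallback: set the geometry by alkyne syn-hydrometalation instead of olefination. Iodide 13 is first coupled (same Negishi conditions) with the TBS ether of 15, and the chain terminus is elaborated to the 2-ynoate (deprotection, oxidation, Ohira–Bestmann, n-BuLi/ClCO2Me). Pd-catalysed syn-hydrostannation (α-stannyl, H and Sn cis), iododestannylation and Negishi coupling with (4-methylpent-3-enyl)zinc bromide then give the same Z-enoate 22 stereospecifically, at the cost of convergence.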